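# Proposed synthesis of 4-hydroxy-2-(4-hydroxy-2-methoxyphenyl)-5-(3-hydroxy-3-methylbutyl)-6-methoxy-1-benzofuran-3-carbaldehyde (25)

## Structural features

The target 25 is a 2-arylbenzofuran-3-carbaldehyde: a benzo ring (ring A) fused to a furan (ring B), a 4-hydroxy-2-methoxyphenyl group (ring C) joined through the C2–C1′ bond, and a formyl group on C3. Ring A is fully differentiated: O1 on C7a, a free hydroxyl on C4 (peri to the formyl group), a 3-hydroxy-3-methylbutyl chain on C5, a methoxy group on C6 and hydrogen only on C7. The molecule has no stereocentre, so no stereocentres stand next to each other and no configuration has to be set or kept. The fragile groups are the electron-rich aldehyde (open to Dakin-type oxidation and to over-reduction), the two phenols, and the tertiary alcohol, which can close onto the neighbouring C4 hydroxyl to a 2,2-dimethylchroman under acid. The real difficulty is regiochemical. The three oxygens of a phloroglucinol-type ring must end as furan oxygen, free phenol and methyl ether with the chain between the last two, and aryl and formyl must be placed on C2 and C3 of a benzofuran whose C7 competes strongly in ordinary electrophilic formylation. The key step exploits the O1–C2=C3 enol-ether unit of ring B: with a tetracoordinate boron on C2, C3 becomes the nucleophilic carbon and a group on boron can shift to C2, so both substituents of the furan double bond enter together.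

## Logic of the disconnections

25 ⇒ 23 (through 24). The two phenolic O–H bonds become O–benzyl bonds and the tertiary O–H bond becomes an O–Si bond. These three protons would quench the organolithium and the chloroiminium ion of the key step. The gain is that 23 already holds every carbon and the formyl group at its final oxidation level. The forward step must cleave the benzyl ethers without reducing the aldehyde or the furan double bond, and must remove silicon without ionising the tertiary centre next to the freed C4 hydroxyl.

23 ⇒ 13 + 17 + 18. The C2–C1′ bond and the C3–CHO bond are cut together. They are the two substituent bonds of the furan enol ether, and cutting both divides the molecule into two aromatic halves of similar size plus a one-carbon unit. The gain is full convergence with no later redox adjustment at C3. The forward step must deliver the electrophile to C3 only and make ring C, not a boron-bound oxygen, migrate.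

17 ⇒ 15 + 16, and 15 ⇒ 14. The C1′–B bond is cut back to a C–Br bond and the O–benzyl bond back to the phenol. Both are standard and leave a cheap bromophenol. The borylation must tolerate an ortho methoxy group.

13 ⇒ 12 ⇒ 11. The O–Si bond is cut first, then the tertiary C–O bond, which leaves a trisubstituted alkene. The alkene is robust through the hot steps that build ring B and lets the chain enter as a prenyl group. The hydration must be Markovnikov and must leave the furan double bond alone.

11 ⇒ 10 ⇒ 8. The C2–C3 bond and then the O1–C2 bond of ring B are cut, which removes a two-carbon acetic acid unit and exposes a salicylaldehyde. The formyl carbon of 8 fixes which ring carbon becomes C3a, so there is no regiochemical question in the ring closure. The cyclisation must expel CO2 so that C2 and C3 are left unsubstituted.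

8 ⇒ 5 ⇒ 3 + 4. The aryl–CH2 bond of the prenyl group is cut back to an O-prenyl ether on the oxygen para to it, and that ether back to the phenol and the allylic bromide. A double [3,3] shift places the chain on the only carbon para to that oxygen, between the methoxy and benzyloxy groups. The forward step requires the second shift to outrun enolisation of the first dienone.

3 ⇒ 2 ⇒ 1. The O–benzyl and then the O–methyl bond are cut. The methyl group goes on the one hydroxyl para to the formyl group, and the benzyl group on one of two hydroxyls made equivalent by symmetry. Each alkylation must stop after one equivalent.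

## Other disconnections considered

Alternative 1: The C2–C1′ bond is cut while C3 carries a carboxyl group tied as an aryl ester to the oxygen on C2′. In the forward key step a catalyst from Pd(OAc)2 and PCy3 (zerovalent palladium) inserts into the C–Br bond of ester A1, palladates the furan C2–H with the help of base and, after reductive elimination, closes the six-membered lactone of coumestan A2.
- In its favour: intramolecular direct arylation of a benzofuran C2–H is an established reaction type, the tether fixes the site, and the C3 carbon is present from the start, so C7 cannot compete. On precedent and on site control of the one-carbon unit it is better than the chosen plan, which rests on an untested step.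
- Against it here: the lactone ties up exactly the two atoms that must end as a methyl ether (the C2′ oxygen) and as an aldehyde. After the coupling the lactone must be reduced to phenol and primary alcohol, the phenol methylated selectively beside a primary and a tertiary alcohol, the primary alcohol re-oxidised, and the benzyl groups removed. The ring A half must also be built as a 3-carboxylic acid and esterified next to the peri benzyloxy group.
- Comparison: both plans are equally convergent and join the same two aromatic halves. The chosen plan forms two bonds at the final oxidation level in one flask and should be several steps shorter.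

Alternative 2: The C2–C3 bond of ring B is cut at the dihydrofuran level. Ring C arrives as a benzyl ether on the future O1, and C3 with its carbon substituent as an aryldiazoacetate. In the forward key step Rh2(OAc)4 (divalent rhodium) takes N2 from diazo ester A3 and the carbene carbon inserts into the benzylic C–H bond next to the ether oxygen (a 1,5 insertion), which closes the five-membered ring as the cis ester A4.
- In its favour: the reaction class is known and normally cis-selective, the two halves are joined by a simple etherification, and connectivity alone fixes aryl on C2 and carbon on C3. On regiocontrol it equals the chosen plan and on precedent it is better.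
- Against it here: it creates two stereocentres that the target does not have. They must be removed by dehydrogenation of a very electron-rich substrate, and the ester must be reduced and re-oxidised to the aldehyde. The carbene faces two electron-rich arenes and several methoxy C–H bonds, so cyclopropanation, ylide formation and other insertions compete. The arylacetate of ring A needs the same oxygen differentiation as 8.
- Comparison: about five operations follow the key step against one in the chosen plan, and the route is more linear.

Alternative 3: Four bonds of ring A are cut (C7–C7a, C4–C5, C6–C7 and C3a–C4), so that ring A is grown onto a finished 2-arylfuran. In the forward key step irradiation of diazo ketone A5 triggers a Wolff rearrangement (the furyl shift makes C7–C7a). A [2+2] addition to the 1-methoxyalkyne A6 makes C4–C5 and C6–C7, and a four-electron ring opening followed by a six-electron ring closure onto the furan makes C3a–C4. Tautomerisation gives phenol A7.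
- In its favour: the substitution pattern of ring A (free C4 hydroxyl, chain on C5, methoxy on C6, hydrogen on C7) follows directly from the mechanism, and the C4 hydroxyl needs no protecting group. On this point it is better than the chosen plan, which spends four steps differentiating the phloroglucinol oxygens and placing the chain. It also forms four C–C bonds in one step against two.
- Against it here: it needs a 2,3,5-trisubstituted furan carrying aryl, ester and diazoacetyl groups and a sensitive ynol ether, both of which take several non-routine steps. The photochemical step is hard to scale. C3 emerges as an ester that must be reduced and re-oxidised beside a free phenol.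
- Comparison: the two plans are equally convergent. The alternative solves ring A more elegantly, but the chosen plan has simpler fragments and a shorter sequence after the key step.

Key step: step 11

Remark on the chemistry: the constitutions of 13, 17 and 23 were checked atom by atom against 25 and needed no correction. Boron is assumed to leave the oxidised intermediate as pinacol hydrogen borate (not as water), and the benzyl, triethylsilyl and pinacol groups are kept on the coupling partners because each is inert to n-BuLi at −78 °C and to the chloroiminium ion.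

## Route

Step 1
Reactants: 1 2,4,6-trihydroxybenzaldehyde
Product: 2 2,6-dihydroxy-4-methoxybenzaldehyde
Conditions: Me2SO4 (1.0 equiv), K2CO3 (1.0 equiv), acetone, 0 °C → rt
Reagents that add atoms: dimethyl sulfate, COS(=O)(=O)OC
Why: Williamson etherification; the C4 hydroxyl, para to the formyl group, is the most acidic and the only one that cannot hydrogen-bond to the carbonyl oxygen, so one equivalent of base and of a hard methylating agent should methylate it alone.

Step 2
Reactants: 2 2,6-dihydroxy-4-methoxybenzaldehyde
Product: 3 2-(benzyloxy)-6-hydroxy-4-methoxybenzaldehyde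
Conditions: BnBr (1.0 equiv), K2CO3, DMF, rt
Reagents that add atoms: benzyl bromide, BrCc1ccccc1
Why: Williamson etherification; the two hydroxyls are equivalent by symmetry, and once one is benzylated the other is locked in a hydrogen bond to the formyl oxygen, so the reaction should stop at the monoether.

Step 3
Reactants: 3 2-(benzyloxy)-6-hydroxy-4-methoxybenzaldehyde; 4 1-bromo-3-methylbut-2-ene
Product: 5 2-(benzyloxy)-4-methoxy-6-[(3-methylbut-2-en-1-yl)oxy]benzaldehyde
Conditions: K2CO3, DMF, 60 °C
Reagents that add atoms: none
Why: Williamson etherification; warming overcomes the hydrogen bond of the last phenol and SN2 attack at the primary allylic carbon of 4 should give the aryl prenyl ether.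

Step 4
Reactants: 5 2-(benzyloxy)-4-methoxy-6-[(3-methylbut-2-en-1-yl)oxy]benzaldehyde
Product: 8 2-(benzyloxy)-6-hydroxy-4-methoxy-3-(3-methylbut-2-en-1-yl)benzaldehyde, via ortho-dienone 6 (not isolated), via para-dienone 7 (not isolated)
Conditions: PhNEt2, 200 °C, sealed tube, Ar
Reagents that add atoms: none
Why: Aromatic para-Claisen–Cope rearrangement; a first [3,3] shift puts the inverted allyl unit on C5 (6), a second [3,3] shift carries it to C3 with the prenyl connectivity restored (7), and enolisation gives the phenol; the flanking oxygens crowd 6 so the Cope shift should outrun enolisation, and the mechanism fixes the new C–C bond between the methoxy and benzyloxy groups, para to the freed hydroxyl.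

Step 5
Reactants: 8 2-(benzyloxy)-6-hydroxy-4-methoxy-3-(3-methylbut-2-en-1-yl)benzaldehyde
Product: 10 2-[3-(benzyloxy)-2-formyl-5-methoxy-4-(3-methylbut-2-en-1-yl)phenoxy]acetic acid, via ethyl aryloxyacetate 9 (not isolated)
Conditions: BrCH2CO2Et, K2CO3, DMF, 50 °C; then 2 M NaOH, rt; then 1 M HCl
Reagents that add atoms: ethyl bromoacetate, CCOC(=O)CBr; sodium hydroxide, [Na+].[OH-]
Why: Williamson etherification of the hydrogen-bonded phenol with the activated bromide, then saponification of 9 in the same flask; the carboxylate does not enolise under these conditions, so the formyl group should survive.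

Step 6
Reactants: 10 2-[3-(benzyloxy)-2-formyl-5-methoxy-4-(3-methylbut-2-en-1-yl)phenoxy]acetic acid
Product: 11 4-(benzyloxy)-6-methoxy-5-(3-methylbut-2-en-1-yl)-1-benzofuran
Conditions: NaOAc, Ac2O, 130 °C
Reagents that add atoms: none
Why: Perkin-type cyclisation; the activated aryloxyacetic acid adds through its alpha carbon to the neighbouring formyl group, and loss of CO2 and water forms the C2–C3 double bond directly, so the 2,3-unsubstituted benzofuran results without a separate decarboxylation.

Step 7
Reactants: 11 4-(benzyloxy)-6-methoxy-5-(3-methylbut-2-en-1-yl)-1-benzofuran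
Product: 12 4-[4-(benzyloxy)-6-methoxy-1-benzofuran-5-yl]-2-methylbutan-2-ol
Conditions: Co(acac)2 (20 mol%), PhSiH3, O2 (1 atm), THF, rt; then PPh3
Reagents that add atoms: dioxygen, O=O
Why: Mukaiyama hydration; a cobalt hydride transfers a hydrogen atom to the trisubstituted alkene to give the tertiary radical (Markovnikov), O2 traps it, and PPh3 reduces the peroxide to the alcohol; the aromatic furan double bond should be a much poorer hydrogen-atom acceptor.

Step 8
Reactants: 12 4-[4-(benzyloxy)-6-methoxy-1-benzofuran-5-yl]-2-methylbutan-2-ol
Product: 13 4-(benzyloxy)-6-methoxy-5-[3-methyl-3-(triethylsilyloxy)butyl]-1-benzofuran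
Conditions: TESOTf, 2,6-lutidine, CH2Cl2, −78 → 0 °C
Reagents that add atoms: triethylsilyl trifluoromethanesulfonate, CC[Si](CC)(CC)OS(=O)(=O)C(F)(F)F
Why: Silyl ether formation; the hindered tertiary alcohol needs the silyl triflate, the lutidine buffer protects the electron-rich benzofuran, and the only acidic proton is masked before the lithiation.

Step 9
Reactants: 14 4-bromo-3-methoxyphenol
Product: 15 4-(benzyloxy)-1-bromo-2-methoxybenzene
Conditions: BnBr, K2CO3, DMF, rt
Reagents that add atoms: benzyl bromide, BrCc1ccccc1
Why: Williamson etherification of the phenol; the aryl bromide is inert under these conditions.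

Step 10
Reactants: 15 4-(benzyloxy)-1-bromo-2-methoxybenzene; 16 bis(pinacolato)diboron
Product: 17 2-[4-(benzyloxy)-2-methoxyphenyl]-4,4,5,5-tetramethyl-1,3,2-dioxaborolane
Conditions: Pd(dppf)Cl2 (3 mol%), KOAc, 1,4-dioxane, 90 °C
Reagents that add atoms: none
Why: Miyaura borylation; zerovalent palladium inserts into the C–Br bond, the acetate-activated diboron transmetalates and reductive elimination gives the aryl boronate; the ortho methoxy group should slow but not block the coupling.

Step 11
Reactants: 13 4-(benzyloxy)-6-methoxy-5-[3-methyl-3-(triethylsilyloxy)butyl]-1-benzofuran; 17 2-[4-(benzyloxy)-2-methoxyphenyl]-4,4,5,5-tetramethyl-1,3,2-dioxaborolane; 18 (chloromethylidene)dimethylammonium chloride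
Product: 23 4-(benzyloxy)-2-[4-(benzyloxy)-2-methoxyphenyl]-6-methoxy-5-[3-methyl-3-(triethylsilyloxy)butyl]-1-benzofuran-3-carbaldehyde, via 2-lithiobenzofuran 19 (not isolated), via lithium boronate complex 20 (not isolated), via 2-boryl-2,3-dihydrobenzofuran iminium chloride 21 (not isolated), via benzofuran-3-ylmethaniminium chloride 22 (not isolated)
Conditions: n-BuLi, THF, −78 °C; 17, −78 → 0 °C; 18, MeCN/THF, −78 → 0 °C; Me3NO (anhydrous), rt → 45 °C; sat. aq. NaHCO3, rt
Reagents that add atoms: water, O
Why: Proposed new method: n-BuLi removes the most acidic proton (C2–H, next to O1) to give 19, which adds to the vacant orbital on boron of 17 to give the tetracoordinate complex 20. In 20 the C2–B bond and the O1 lone pair both push electron density to C3, so the chloroiminium ion 18 should attack C3, and the oxocarbenium character developing at C2 is quenched by an anti 1,2-shift of ring C from boron to C2 (21, aryl trans to the new one-carbon unit, racemic, both centres transient). Me3NO then inserts oxygen into the C2–B bond, and loss of the borate together with the now acidic C3–H restores the furan as iminium salt 22, which aqueous NaHCO3 hydrolyses to 23. Keeping the formyl carbon as an iminium ion until boron has left guards it against oxidation and against opening of a free hemiketal. The closest known reaction type is the electrophile-triggered 1,2-metallate rearrangement of indol-2-yl and furan-2-yl boronate complexes with carbon electrophiles followed by oxidative removal of boron; a chloroiminium ion as formyl cation equivalent on a benzofuran-2-yl complex is the new element. No ring is closed and no stereocentre survives. Attack at C3 (not at the boron-bearing C2, the ipso carbon of ring C or C7 of ring A) rests on the enol-ether polarisation of the ate complex, the low temperature and the use of about one equivalent of 18. Aryl migration, not oxygen migration, is expected because the electron-rich aryl group is the better migrating group and the dioxaborolane ring resists expansion.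

Step 12
Reactants: 23 4-(benzyloxy)-2-[4-(benzyloxy)-2-methoxyphenyl]-6-methoxy-5-[3-methyl-3-(triethylsilyloxy)butyl]-1-benzofuran-3-carbaldehyde
Product: 25 4-hydroxy-2-(4-hydroxy-2-methoxyphenyl)-5-(3-hydroxy-3-methylbutyl)-6-methoxy-1-benzofuran-3-carbaldehyde, via bisphenol triethylsilyl ether 24 (not isolated)
Conditions: H2 (1 atm), Pd/C, EtOAc, rt; filter; then HF·pyridine, pyridine, THF, 0 °C → rt
Reagents that add atoms: none
Why: Hydrogenolysis of both aryl benzyl ethers in neutral ethyl acetate, where the push–pull aldehyde (a vinylogous formate) and the tetrasubstituted furan double bond should react far more slowly; buffered HF·pyridine then cleaves the tertiary silyl ether of 24 without ionising the tertiary centre toward chroman formation.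

## Compound list

1 | 2,4,6-trihydroxybenzaldehyde | O=Cc1c(O)cc(O)cc1O | starting material
2 | 2,6-dihydroxy-4-methoxybenzaldehyde | O=Cc1c(O)cc(OC)cc1O | intermediate
3 | 2-(benzyloxy)-6-hydroxy-4-methoxybenzaldehyde | O=Cc1c(O)cc(OC)cc1OCc1ccccc1 | intermediate
4 | 1-bromo-3-methylbut-2-ene | CC(C)=CCBr | starting material
5 | 2-(benzyloxy)-4-methoxy-6-[(3-methylbut-2-en-1-yl)oxy]benzaldehyde | O=Cc1c(OCC=C(C)C)cc(OC)cc1OCc1ccccc1 | intermediate
6 | 2-(benzyloxy)-4-methoxy-5-(2-methylbut-3-en-2-yl)-6-oxocyclohexa-1,3-diene-1-carbaldehyde (racemic) | O=CC1=C(OCc2ccccc2)C=C(OC)C(C(C)(C)C=C)C1=O | intermediate (not isolated)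
7 | 2-(benzyloxy)-4-methoxy-3-(3-methylbut-2-en-1-yl)-6-oxocyclohexa-1,4-diene-1-carbaldehyde (racemic) | O=CC1=C(OCc2ccccc2)C(CC=C(C)C)C(OC)=CC1=O | intermediate (not isolated)
8 | 2-(benzyloxy)-6-hydroxy-4-methoxy-3-(3-methylbut-2-en-1-yl)benzaldehyde | O=Cc1c(O)cc(OC)c(CC=C(C)C)c1OCc1ccccc1 | intermediate
9 | ethyl 2-[3-(benzyloxy)-2-formyl-5-methoxy-4-(3-methylbut-2-en-1-yl)phenoxy]acetate | CCOC(=O)COc1cc(OC)c(CC=C(C)C)c(OCc2ccccc2)c1C=O | intermediate (not isolated)
10 | 2-[3-(benzyloxy)-2-formyl-5-methoxy-4-(3-methylbut-2-en-1-yl)phenoxy]acetic acid | OC(=O)COc1cc(OC)c(CC=C(C)C)c(OCc2ccccc2)c1C=O | intermediate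
11 | 4-(benzyloxy)-6-methoxy-5-(3-methylbut-2-en-1-yl)-1-benzofuran | COc1cc2occc2c(OCc2ccccc2)c1CC=C(C)C | intermediate
12 | 4-[4-(benzyloxy)-6-methoxy-1-benzofuran-5-yl]-2-methylbutan-2-ol | COc1cc2occc2c(OCc2ccccc2)c1CCC(C)(C)O | intermediate
13 | 4-(benzyloxy)-6-methoxy-5-[3-methyl-3-(triethylsilyloxy)butyl]-1-benzofuran | CC[Si](CC)(CC)OC(C)(C)CCc1c(OC)cc2occc2c1OCc1ccccc1 | intermediate
14 | 4-bromo-3-methoxyphenol | COc1cc(O)ccc1Br | starting material
15 | 4-(benzyloxy)-1-bromo-2-methoxybenzene | COc1cc(OCc2ccccc2)ccc1Br | intermediate
16 | bis(pinacolato)diboron | CC1(C)OB(OC1(C)C)B1OC(C)(C)C(C)(C)O1 | starting material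
17 | 2-[4-(benzyloxy)-2-methoxyphenyl]-4,4,5,5-tetramethyl-1,3,2-dioxaborolane | COc1cc(OCc2ccccc2)ccc1B1OC(C)(C)C(C)(C)O1 | intermediate
18 | (chloromethylidene)dimethylammonium chloride | C[N+](C)=CCl.[Cl-] | starting material
19 | {4-(benzyloxy)-6-methoxy-5-[3-methyl-3-(triethylsilyloxy)butyl]-1-benzofuran-2-yl}lithium | [Li]c1cc2c(OCc3ccccc3)c(CCC(C)(C)O[Si](CC)(CC)CC)c(OC)cc2o1 | intermediate (not isolated)
20 | lithium {4-(benzyloxy)-6-methoxy-5-[3-methyl-3-(triethylsilyloxy)butyl]-1-benzofuran-2-yl}[4-(benzyloxy)-2-methoxyphenyl](pinacolato)borate | [Li+].COc1cc(OCc2ccccc2)ccc1[B-]1(OC(C)(C)C(C)(C)O1)c1cc2c(OCc3ccccc3)c(CCC(C)(C)O[Si](CC)(CC)CC)c(OC)cc2o1 | intermediate (not isolated)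
21 | {4-(benzyloxy)-2-[4-(benzyloxy)-2-methoxyphenyl]-6-methoxy-5-[3-methyl-3-(triethylsilyloxy)butyl]-2-(4,4,5,5-tetramethyl-1,3,2-dioxaborolan-2-yl)-2,3-dihydro-1-benzofuran-3-yl}methylidene(dimethyl)ammonium chloride (racemic, aryl trans to the iminiomethyl group, one enantiomer drawn) | C[N+](C)=C[C@@H]1c2c(OCc3ccccc3)c(CCC(C)(C)O[Si](CC)(CC)CC)c(OC)cc2O[C@@]1(B4OC(C)(C)C(C)(C)O4)c5ccc(OCc6ccccc6)cc5OC.[Cl-] | intermediate (not isolated)
22 | {4-(benzyloxy)-2-[4-(benzyloxy)-2-methoxyphenyl]-6-methoxy-5-[3-methyl-3-(triethylsilyloxy)butyl]-1-benzofuran-3-yl}methylidene(dimethyl)ammonium chloride | C[N+](C)=Cc1c(-c2ccc(OCc3ccccc3)cc2OC)oc2cc(OC)c(CCC(C)(C)O[Si](CC)(CC)CC)c(OCc3ccccc3)c12.[Cl-] | intermediate (not isolated)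
23 | 4-(benzyloxy)-2-[4-(benzyloxy)-2-methoxyphenyl]-6-methoxy-5-[3-methyl-3-(triethylsilyloxy)butyl]-1-benzofuran-3-carbaldehyde | O=Cc1c(-c2ccc(OCc3ccccc3)cc2OC)oc2cc(OC)c(CCC(C)(C)O[Si](CC)(CC)CC)c(OCc3ccccc3)c12 | intermediate
24 | 4-hydroxy-2-(4-hydroxy-2-methoxyphenyl)-6-methoxy-5-[3-methyl-3-(triethylsilyloxy)butyl]-1-benzofuran-3-carbaldehyde | O=Cc1c(-c2ccc(O)cc2OC)oc2cc(OC)c(CCC(C)(C)O[Si](CC)(CC)CC)c(O)c12 | intermediate (not isolated)
25 | 4-hydroxy-2-(4-hydroxy-2-methoxyphenyl)-5-(3-hydroxy-3-methylbutyl)-6-methoxy-1-benzofuran-3-carbaldehyde | COc1cc(O)ccc1-c1oc2cc(OC)c(CCC(C)(C)O)c(O)c2c1C=O | target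

## Step count and least certain steps

Total: 12 steps. Longest linear sequence: 10 steps (steps 1 to 8, 11 and 12); steps 9 and 10 form the second branch.

Step 11 (key step, new method). The chloroiminium ion may attack the ipso carbon of ring C or a pinacol oxygen instead of C3, which would break up the ate complex. Oxidation of the hindered tertiary C–B bond may stall, or the N-oxide may oxidise the iminium carbon. The oxidised intermediate may also open and reclose onto the formyl carbon, scrambling the skeleton to a 3-aroyl isomer. The fallback uses known reaction types only, sets out from 13 and returns at 23. Lithiation of 13 at C2, borylation with B(OMe)3 and oxidation with H2O2 should give 4-(benzyloxy)-6-methoxy-5-[3-methyl-3-(triethylsilyloxy)butyl]-1-benzofuran-2(3H)-one F1. Vilsmeier haloformylation of this lactone with an excess of 18 in CH2Cl2, buffered with a hindered pyridine, attacks the enol carbon C3 and replaces the lactone oxygen by chlorine, giving 4-(benzyloxy)-2-chloro-6-methoxy-5-[3-methyl-3-(triethylsilyloxy)butyl]-1-benzofuran-3-carbaldehyde F2. Suzuki–Miyaura coupling of F2 with 17 (Pd(PPh3)4, K3PO4, dioxane/water) then gives 23. Here C3 is formylated as a lactone enol, so C7 cannot compete.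

Step 4. The first dienone may enolise before the Cope shift, which would leave the inverted allyl group on the ortho carbon, and the prenyl ether may ionise at 200 °C. The fallback sets out from 2 and returns at 11, with the furan made first and the chain added by ortho C-alkylation of a phenoxide.
- Alkylation of one of the two equivalent hydroxyls of 2 with ethyl bromoacetate and saponification should give 2-(2-formyl-3-hydroxy-5-methoxyphenoxy)acetic acid F3.
- NaOAc/Ac2O closes the furan and acetylates the phenol to 6-methoxy-1-benzofuran-4-yl acetate F4.
- Methanolysis (K2CO3, MeOH) gives 6-methoxy-1-benzofuran-4-ol F5.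
- The phenoxide formed with NaH in toluene is alkylated by 4 at its only free ortho carbon to give 6-methoxy-5-(3-methylbut-2-en-1-yl)-1-benzofuran-4-ol F6.
- Benzylation (BnBr, K2CO3) gives 11.

Step 1. Methylation may continue to a second hydroxyl or occur on a ring carbon, since the phloroglucinol anion is ambident. The fallback sets out from 1 and returns at 2. Exhaustive methylation (Me2SO4, K2CO3) gives 2,4,6-trimethoxybenzaldehyde F7, and an excess of AlCl3 in chlorobenzene at 80 °C then cleaves the two ortho methyl ethers through the chelate with the formyl oxygen while the para methyl ether stays.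

Step 7. Hydrogen-atom transfer to the furan C2–C3 bond, or oxidation at the benzylic ether, may compete with hydration of the prenyl group. The fallback sets out from 8 and returns at 12, with hydration done before any furan exists and ring B built under basic conditions that tolerate a free tertiary alcohol.
- The same cobalt-catalysed hydration on 8 should give 2-(benzyloxy)-6-hydroxy-3-(3-hydroxy-3-methylbutyl)-4-methoxybenzaldehyde F8.
- Ethyl bromoacetate and K2CO3 in DMF at 120 °C alkylate the phenol and close the ring by aldol condensation to ethyl 4-(benzyloxy)-5-(3-hydroxy-3-methylbutyl)-6-methoxy-1-benzofuran-2-carboxylate F9.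
- Saponification gives 4-(benzyloxy)-5-(3-hydroxy-3-methylbutyl)-6-methoxy-1-benzofuran-2-carboxylic acid F10.
- Protodecarboxylation with catalytic Ag2CO3 and AcOH in DMSO at 120 °C gives 12.

Step 12. Hydrogenolysis may also reduce the formyl group or saturate the furan double bond, and the C4 benzyl ether, flanked by the chain and the peri aldehyde, may cleave slowly. The fallback sets out from 23 and returns at 24, replacing reduction by Lewis-acid cleavage with a cation trap. BCl3 and pentamethylbenzene in CH2Cl2 at −78 °C should remove both benzyl groups within minutes, before the tertiary silyl ether is attacked, and HF·pyridine then converts 24 into 25 as in the main route.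

## Further compounds

F1 | step 11 | 4-(benzyloxy)-6-methoxy-5-[3-methyl-3-(triethylsilyloxy)butyl]-1-benzofuran-2(3H)-one | O=C1Cc2c(OCc3ccccc3)c(CCC(C)(C)O[Si](CC)(CC)CC)c(OC)cc2O1
F2 | step 11 | 4-(benzyloxy)-2-chloro-6-methoxy-5-[3-methyl-3-(triethylsilyloxy)butyl]-1-benzofuran-3-carbaldehyde | O=Cc1c(Cl)oc2cc(OC)c(CCC(C)(C)O[Si](CC)(CC)CC)c(OCc3ccccc3)c12
F3 | step 4 | 2-(2-formyl-3-hydroxy-5-methoxyphenoxy)acetic acid | OC(=O)COc1cc(OC)cc(O)c1C=O
F4 | step 4 | 6-methoxy-1-benzofuran-4-yl acetate | CC(=O)Oc1cc(OC)cc2occc12
F5 | step 4 | 6-methoxy-1-benzofuran-4-ol | COc1cc(O)c2ccoc2c1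
F6 | step 4 | 6-methoxy-5-(3-methylbut-2-en-1-yl)-1-benzofuran-4-ol | COc1cc2occc2c(O)c1CC=C(C)C
F7 | step 1 | 2,4,6-trimethoxybenzaldehyde | COc1cc(OC)c(C=O)c(OC)c1
F8 | step 7 | 2-(benzyloxy)-6-hydroxy-3-(3-hydroxy-3-methylbutyl)-4-methoxybenzaldehyde | O=Cc1c(O)cc(OC)c(CCC(C)(C)O)c1OCc1ccccc1
F9 | step 7 | ethyl 4-(benzyloxy)-5-(3-hydroxy-3-methylbutyl)-6-methoxy-1-benzofuran-2-carboxylate | CCOC(=O)c1cc2c(OCc3ccccc3)c(CCC(C)(C)O)c(OC)cc2o1
F10 | step 7 | 4-(benzyloxy)-5-(3-hydroxy-3-methylbutyl)-6-methoxy-1-benzofuran-2-carboxylic acid | OC(=O)c1cc2c(OCc3ccccc3)c(CCC(C)(C)O)c(OC)cc2o1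
F0 | step 12 | none | none
A1 | alternative 1 | 5-(benzyloxy)-2-bromophenyl 4-(benzyloxy)-5-(3-hydroxy-3-methylbutyl)-6-methoxy-1-benzofuran-3-carboxylate | O=C(Oc1cc(OCc2ccccc2)ccc1Br)c1coc2cc(OC)c(CCC(C)(C)O)c(OCc3ccccc3)c12
A2 | alternative 1 | 3,7-bis(benzyloxy)-8-(3-hydroxy-3-methylbutyl)-9-methoxy-6H-[1]benzofuro[3,2-c]chromen-6-one | O=C1Oc2cc(OCc3ccccc3)ccc2-c2oc3cc(OC)c(CCC(C)(C)O)c(OCc4ccccc4)c3c21
A3 | alternative 2 | methyl 2-{2-{[4-(benzyloxy)-2-methoxyphenyl]methoxy}-6-(tert-butyldimethylsilyloxy)-4-methoxy-5-[3-methyl-3-(triethylsilyloxy)butyl]phenyl}-2-diazoacetate | COC(=O)C(=[N+]=[N-])c1c(OCc2ccc(OCc3ccccc3)cc2OC)cc(OC)c(CCC(C)(C)O[Si](CC)(CC)CC)c1O[Si](C)(C)C(C)(C)C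
A4 | alternative 2 | methyl cis-2-[4-(benzyloxy)-2-methoxyphenyl]-4-(tert-butyldimethylsilyloxy)-6-methoxy-5-[3-methyl-3-(triethylsilyloxy)butyl]-2,3-dihydro-1-benzofuran-3-carboxylate (racemic, one enantiomer drawn) | COC(=O)[C@@H]1[C@H](c2ccc(OCc3ccccc3)cc2OC)Oc2cc(OC)c(CCC(C)(C)O[Si](CC)(CC)CC)c(O[Si](C)(C)C(C)(C)C)c21
A5 | alternative 3 | methyl 2-[4-(benzyloxy)-2-methoxyphenyl]-5-(2-diazoacetyl)furan-3-carboxylate | COC(=O)c1cc(C(=O)C=[N+]=[N-])oc1-c1ccc(OCc2ccccc2)cc1OC
A6 | alternative 3 | triethyl[(6-methoxy-2-methylhex-5-yn-2-yl)oxy]silane | COC#CCCC(C)(C)O[Si](CC)(CC)CC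
A7 | alternative 3 | methyl 2-[4-(benzyloxy)-2-methoxyphenyl]-4-hydroxy-6-methoxy-5-[3-methyl-3-(triethylsilyloxy)butyl]-1-benzofuran-3-carboxylate | COC(=O)c1c(-c2ccc(OCc3ccccc3)cc2OC)oc2cc(OC)c(CCC(C)(C)O[Si](CC)(CC)CC)c(O)c12
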